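**Plan**

1. Numbering (daucane): C1 quaternary ring-fusion C (CH3), C2 CHOH, C3 CH2, C4 C(OH)(i-Pr), C5 ring-fusion CH, C6 CHO-ester, C7 CH2, C8 C(CH3)–O, C9 CH–O, C10 CHO-ester; β is the face of the C1 methyl. The retrosynthesis cuts the two ester C–O bonds and the epoxide, then C6–C7, then C4–i-Pr, O–C6, C9–C10, C5–C6 and C1–C10.
2. Enabling feature: C6 and C9 both carry oxygen and stand 1,4 across the seven-membered ring, with C7–C8 between them. One oxygen can therefore tie C6 to C9 in an oxane (O, C6, C5, C1, C10, C9) whose C9 2-propenyl group (C8=C7) is the allyl ether of a C6 carbanion. A [2,3]-Wittig shift then forms C6–C7, sets C6, places C8=C9 and turns the oxane into the carbocycle, leaving the oxygen on C6.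
3. Forward ring order: five-membered ring (from the cyclopentenone) → cis-fused oxane (step 10) → seven-membered ring by oxygen extrusion (step 12) → epoxide (step 14); esters last.
4. Stereochemistry: C2 from (S)-4-silyloxycyclopentenone; C1 by anti conjugate addition; C5 by enolate trapping (cis fusion); C9/C10 by reagent-controlled syn alkoxyallylboration; C4 by convex-face addition; C6 by transfer from C9 in the rearrangement; epoxide by delivery from the C10 hydroxyl.

Key step: step 12

Remark: the acetal centre C6 in 14–16 is carried as an anomeric mixture, because reductive lithiation in step 12 erases it.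

**Route**

Step 1
Reactants: 1 (S)-4-(tert-butyldimethylsilyloxy)cyclopent-2-en-1-one
Product: 2 (3S,4S)-4-(tert-butyldimethylsilyloxy)-3-methyl-1-(trimethylsilyloxy)cyclopent-1-ene
Conditions: MeMgBr, CuBr·SMe2 (10 mol%), Me3SiCl, DMPU, THF, −78 °C
Reagents that add atoms: methylmagnesium bromide, C[Mg]Br; chlorotrimethylsilane, C[Si](C)(C)Cl
Why: Copper-catalysed conjugate addition should occur anti to the silyloxy group, and the chlorosilane traps the enolate regiospecifically as the silyl enol ether needed for step 2.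

Step 2
Reactants: 2 (3S,4S)-4-(tert-butyldimethylsilyloxy)-3-methyl-1-(trimethylsilyloxy)cyclopent-1-ene
Product: 3 (S)-4-(tert-butyldimethylsilyloxy)-3-methylcyclopent-2-en-1-one
Conditions: Pd(OAc)2 (1.05 equiv), MeCN, rt
Reagents that add atoms: none
Why: Saegusa–Ito oxidation: the divalent palladium enolate undergoes β-hydride elimination toward the methyl-bearing carbon, restoring the enone with the methyl on the β-carbon and leaving the silyloxy stereocentre untouched.

Step 3
Reactants: 3 (S)-4-(tert-butyldimethylsilyloxy)-3-methylcyclopent-2-en-1-one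
Product: 4 4-(tert-butyldimethylsilyloxy)-3-ethenyl-3-methyl-1-(trimethylsilyloxy)cyclopent-1-ene (ethenyl trans, methyl cis to the silyloxy group)
Conditions: CH2=CHMgBr, CuBr·SMe2 (20 mol%), Me3SiCl, DMPU, THF, −78 → −40 °C
Reagents that add atoms: vinylmagnesium bromide, C=C[Mg]Br; chlorotrimethylsilane, C[Si](C)(C)Cl
Why: Chlorosilane-accelerated, copper-catalysed conjugate addition should create quaternary C1 with the vinyl group anti to the neighbouring silyloxy group (methyl cis to it, as in the target) and gives the C4=C5 silyl enol ether regiospecifically.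

Step 4
Reactants: 4 4-(tert-butyldimethylsilyloxy)-3-ethenyl-3-methyl-1-(trimethylsilyloxy)cyclopent-1-ene
Product: 5 2-(dimethoxymethyl)-3-ethenyl-3-methyl-4-(tert-butyldimethylsilyloxy)cyclopentan-1-one (dimethoxymethyl cis to ethenyl; methyl cis to silyloxy)
Conditions: HC(OMe)3, Me3SiOTf (10 mol%), CH2Cl2, −78 °C
Reagents that add atoms: trimethyl orthoformate, COC(OC)OC
Why: Mukaiyama-type alkylation of the silyl enol ether by the dimethoxycarbenium ion installs C6 at the aldehyde oxidation level; attack should come anti to the C1 methyl, which the cis silyloxy group holds pseudo-axial, so C6 ends cis to the vinyl group (C5 stays epimerisable and the cis-fused bicycle of step 10 is the thermodynamic one).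

Step 5
Reactants: 5 2-(dimethoxymethyl)-3-ethenyl-3-methyl-4-(tert-butyldimethylsilyloxy)cyclopentan-1-one
Product: 6 2-(dimethoxymethyl)-1-methyl-3-oxo-5-(tert-butyldimethylsilyloxy)cyclopentane-1-carbaldehyde (formyl cis to dimethoxymethyl, trans to silyloxy)
Conditions: O3, CH2Cl2, −78 °C; PPh3, −78 °C → rt
Reagents that add atoms: ozone, [O-][O+]=O
Why: Ozonolysis with reductive work-up cleaves the only alkene to the C10 aldehyde without touching the acetal, ketone or silyl ether.

Step 6
Reactants: 7 4-methoxyphenol; 8 3-chloro-2-methylprop-1-ene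
Product: 9 1-methoxy-4-[(2-methylprop-2-en-1-yl)oxy]benzene
Conditions: K2CO3, acetone, reflux
Reagents that add atoms: none
Why: Williamson ether synthesis of a phenoxide with a primary allylic chloride.

Step 7
Reactants: 9 1-methoxy-4-[(2-methylprop-2-en-1-yl)oxy]benzene; 6 2-(dimethoxymethyl)-1-methyl-3-oxo-5-(tert-butyldimethylsilyloxy)cyclopentane-1-carbaldehyde
Product: 11 2-(dimethoxymethyl)-3-[1-hydroxy-2-(4-methoxyphenoxy)-3-methylbut-3-en-1-yl]-3-methyl-4-(tert-butyldimethylsilyloxy)cyclopentan-1-one (side chain 1,2-syn: C10–OH, C9–OAr), via allylborane 10 (not isolated)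
Conditions: 9, s-BuLi, THF, −78 °C; (−)-Ipc2BOMe; BF3·OEt2; then 6, −78 °C; HOCH2CH2NH2 work-up
Reagents that add atoms: none
Why: Brown (Z)-γ-alkoxyallylboration: lithiation of 9, borylation and BF3 release give the (Z)-allylborane 10, which should add to the aldehyde (faster than to the ketone at −78 °C) through a chair six-membered transition state, the (Z) geometry giving the 9,10-syn relationship and the isopinocampheyl groups from (+)-α-pinene selecting the aldehyde face (reagent control).

Step 8
Reactants: 11 2-(dimethoxymethyl)-3-[1-hydroxy-2-(4-methoxyphenoxy)-3-methylbut-3-en-1-yl]-3-methyl-4-(tert-butyldimethylsilyloxy)cyclopentan-1-one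
Product: 12 the C10 triethylsilyl ether of 11
Conditions: Et3SiOTf, 2,6-lutidine, CH2Cl2, −78 °C
Reagents that add atoms: triethylsilyl trifluoromethanesulfonate, CC[Si](CC)(CC)OS(=O)(=O)C(F)(F)F
Why: Silylation with the silyl triflate and a hindered base blocks the neopentyl C10 hydroxyl, so that only the C9 oxygen can later close onto C6.

Step 9
Reactants: 12 the C10 triethylsilyl ether of 11
Product: 13 2-(dimethoxymethyl)-3-[2-hydroxy-3-methyl-1-(triethylsilyloxy)but-3-en-1-yl]-3-methyl-4-(tert-butyldimethylsilyloxy)cyclopentan-1-one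
Conditions: (NH4)2Ce(NO3)6, pyridine, MeCN/H2O (4:1), 0 °C
Reagents that add atoms: none
Why: Oxidative cleavage of the 4-methoxyphenyl ether by the buffered ceric salt should release the C9 hydroxyl and leave silyl ethers, acetal and alkene intact.

Step 10
Reactants: 13 2-(dimethoxymethyl)-3-[2-hydroxy-3-methyl-1-(triethylsilyloxy)but-3-en-1-yl]-3-methyl-4-(tert-butyldimethylsilyloxy)cyclopentan-1-one
Product: 15 cis-fused 4a-methyl-1-(phenylsulfanyl)-3-(prop-1-en-2-yl)-4-(triethylsilyloxy)-5-(tert-butyldimethylsilyloxy)hexahydrocyclopenta[c]pyran-7(1H)-one (oxane O between C6 and C9; 2-propenyl, C10 silyloxy and the five-membered ring on one face), via cyclic methyl acetal 14 (not isolated)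
Conditions: PhSH (1.3 equiv), BF3·OEt2 (0.3 equiv), 4 Å sieves, CH2Cl2, −78 → −30 °C
Reagents that add atoms: thiophenol, Sc1ccccc1
Why: Lewis-acid-catalysed transacetalisation closes the oxane by attack of the C9 hydroxyl on the C6 oxocarbenium ion (six-membered ring, cis fusion imposed by the cis C6/C10 substituents), and thiophenol then exchanges the anomeric methoxy group to give the O,S-acetal needed for reductive lithiation.

Step 11
Reactants: 15 cis-fused 4a-methyl-1-(phenylsulfanyl)-3-(prop-1-en-2-yl)-4-(triethylsilyloxy)-5-(tert-butyldimethylsilyloxy)hexahydrocyclopenta[c]pyran-7(1H)-one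
Product: 16 cis-fused 4a-methyl-1-(phenylsulfanyl)-7-(propan-2-yl)-3-(prop-1-en-2-yl)-4-(triethylsilyloxy)-5-(tert-butyldimethylsilyloxy)octahydrocyclopenta[c]pyran-7-ol (isopropyl cis to the ring-fusion H)
Conditions: i-PrMgCl, CeCl3, THF, −78 → 0 °C
Reagents that add atoms: isopropylmagnesium chloride, CC(C)[Mg]Cl
Why: Organocerium addition to the hindered, enolisable ketone; the nucleophile should add on the convex face of the cis-fused bicycle, anti to the adjacent C5–C6 bond, placing the isopropyl group cis to H-5 and the hydroxyl α.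

Step 12
Reactants: 16 cis-fused 4a-methyl-1-(phenylsulfanyl)-7-(propan-2-yl)-3-(prop-1-en-2-yl)-4-(triethylsilyloxy)-5-(tert-butyldimethylsilyloxy)octahydrocyclopenta[c]pyran-7-ol
Product: 18 2β-(tert-butyldimethylsilyloxy)-10α-(triethylsilyloxy)dauc-8-ene-4α,6β-diol (H-5 β, cis ring fusion), via 6-lithio-oxane 17 (not isolated)
Conditions: n-BuLi (1.05 equiv), THF, −78 °C; lithium 4,4'-di-tert-butylbiphenylide (LiDBB, 2.2 equiv), −78 → −40 °C; NH4Cl (aq)
Reagents that add atoms: none
Why: Proposed new method: two single-electron transfers from LiDBB cleave the C6–S bond to give the 6-lithio-oxane 17, whose carbanion attacks the terminal carbon C7 of the C9 2-propenyl group in a concerted suprafacial [2,3]-sigmatropic (Wittig) shift while the C9–O bond breaks, so the ring oxygen is extruded as the C6 alkoxide and C8=C9 appears. The closest known reaction type is the Wittig–Still rearrangement and its reductive-lithiation variant on acyclic α-(allyloxy)alkyl phenyl sulfides; an endocyclic carbanion with an exocyclic alkenyl group, which turns an oxane into a cycloheptenol, has not been shown. The seven-membered carbocycle (C5, C6, C7, C8, C9, C10, C1) closes through the usual five-membered envelope transition state (C6, O, C9, C8, C7), here bridged by C5–C1–C10 and so resembling an 8-oxabicyclo[3.2.1]oct-6-ene, reached when the 2-propenyl group is axial and 1,3 to C6 across the ring oxygen. The only new stereocentre, C6, is set by C9: C7 can reach C6 only on the oxane face that carries the 2-propenyl group, so the C9 configuration (lost as C9 becomes sp2) is transferred to C6, and the ring forces the cis C8=C9 bond. The step needs the [2,3] shift to beat the [1,2] shift (ring contraction by C6–C9 bonding), protonation by solvent and β-elimination; low temperature, the absence of a leaving group on C5, prior deprotonation of the C4 hydroxyl, and epimerisation of C6–Li to the reactive arrangement trans to the 2-propenyl group should secure this.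

Step 13
Reactants: 18 2β-(tert-butyldimethylsilyloxy)-10α-(triethylsilyloxy)dauc-8-ene-4α,6β-diol
Product: 19 2β-(tert-butyldimethylsilyloxy)dauc-8-ene-4α,6β,10α-triol
Conditions: PPTS (cat.), MeOH, 0 °C
Reagents that add atoms: none
Why: Acid-catalysed methanolysis should remove the secondary triethylsilyl ether selectively in the presence of the more robust tert-butyldimethylsilyl ether.

Step 14
Reactants: 19 2β-(tert-butyldimethylsilyloxy)dauc-8-ene-4α,6β,10α-triol
Product: 20 8α,9α-epoxy-2β-(tert-butyldimethylsilyloxy)daucane-4α,6β,10α-triol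
Conditions: VO(acac)2 (5 mol%), t-BuOOH, CH2Cl2, 0 °C → rt
Reagents that add atoms: tert-butyl hydroperoxide, CC(C)(C)OO
Why: Hydroxyl-directed vanadium-catalysed epoxidation: the allylic C10 alkoxide binds vanadium and delivers oxygen to the face of C8=C9 syn to it (α), allylic delivery being much faster than delivery from the homoallylic C6 hydroxyl.

Step 15
Reactants: 20 8α,9α-epoxy-2β-(tert-butyldimethylsilyloxy)daucane-4α,6β,10α-triol
Product: 21 6β,10α-bis(angeloyloxy)-8α,9α-epoxy-2β-(tert-butyldimethylsilyloxy)daucan-4α-ol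
Conditions: angelic acid, 2,4,6-trichlorobenzoyl chloride, Et3N, toluene, rt; then 20, 75 °C
Reagents that add atoms: angelic acid, C/C=C(/C)C(=O)O
Why: Yamaguchi-type mixed-anhydride acylation without a nucleophilic catalyst should esterify both hindered secondary hydroxyls while keeping the (Z) geometry of the angelate; the tertiary C4 hydroxyl does not react.

Step 16
Reactants: 21 6β,10α-bis(angeloyloxy)-8α,9α-epoxy-2β-(tert-butyldimethylsilyloxy)daucan-4α-ol
Product: 22 6β,10α-bis(angeloyloxy)-8α,9α-epoxydaucane-2β,4α-diol (CNP0265715.3)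
Conditions: Bu4NF, AcOH (1:1), THF, 0 °C → rt
Reagents that add atoms: none
Why: Acetic-acid-buffered fluoride should cleave the silyl ether without opening the epoxide, moving an acyl group or isomerising angelate to tiglate.

**Compound list**

1 | (S)-4-(tert-butyldimethylsilyloxy)cyclopent-2-en-1-one | C1=CC(=O)C[C@@H]1O[Si](C)(C)C(C)(C)C | starting material
2 | (3S,4S)-4-(tert-butyldimethylsilyloxy)-3-methyl-1-(trimethylsilyloxy)cyclopent-1-ene | C[C@H]1C=C(O[Si](C)(C)C)C[C@@H]1O[Si](C)(C)C(C)(C)C | intermediate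
3 | (S)-4-(tert-butyldimethylsilyloxy)-3-methylcyclopent-2-en-1-one | CC1=CC(=O)C[C@@H]1O[Si](C)(C)C(C)(C)C | intermediate
4 | 4-(tert-butyldimethylsilyloxy)-3-ethenyl-3-methyl-1-(trimethylsilyloxy)cyclopent-1-ene (ethenyl trans to silyloxy) | C=C[C@@]1(C)C=C(O[Si](C)(C)C)C[C@@H]1O[Si](C)(C)C(C)(C)C | intermediate
5 | 2-(dimethoxymethyl)-3-ethenyl-3-methyl-4-(tert-butyldimethylsilyloxy)cyclopentan-1-one | C=C[C@@]1(C)[C@@H](C(OC)OC)C(=O)C[C@@H]1O[Si](C)(C)C(C)(C)C | intermediate
6 | 2-(dimethoxymethyl)-1-methyl-3-oxo-5-(tert-butyldimethylsilyloxy)cyclopentane-1-carbaldehyde | O=C[C@@]1(C)[C@@H](C(OC)OC)C(=O)C[C@@H]1O[Si](C)(C)C(C)(C)C | intermediate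
7 | 4-methoxyphenol | COc1ccc(O)cc1 | starting material
8 | 3-chloro-2-methylprop-1-ene | C=C(C)CCl | starting material
9 | 1-methoxy-4-[(2-methylprop-2-en-1-yl)oxy]benzene | C=C(C)COc1ccc(OC)cc1 | intermediate
10 | [(Z)-3-(4-methoxyphenoxy)-2-methylprop-2-en-1-yl]bis(isopinocampheyl)borane (isopinocampheyl from (+)-α-pinene) | COc1ccc(O/C=C(/C)CB([C@@H]2C[C@@H]3C[C@H]([C@H]2C)C3(C)C)[C@@H]2C[C@@H]3C[C@H]([C@H]2C)C3(C)C)cc1 | intermediate (not isolated)
11 | 2-(dimethoxymethyl)-3-[1-hydroxy-2-(4-methoxyphenoxy)-3-methylbut-3-en-1-yl]-3-methyl-4-(tert-butyldimethylsilyloxy)cyclopentan-1-one (1,2-syn side chain) | COc1ccc(O[C@H](C(C)=C)[C@H](O)[C@@]2(C)[C@@H](C(OC)OC)C(=O)C[C@@H]2O[Si](C)(C)C(C)(C)C)cc1 | intermediate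
12 | C10 triethylsilyl ether of 11 | COc1ccc(O[C@H](C(C)=C)[C@H](O[Si](CC)(CC)CC)[C@@]2(C)[C@@H](C(OC)OC)C(=O)C[C@@H]2O[Si](C)(C)C(C)(C)C)cc1 | intermediate
13 | 2-(dimethoxymethyl)-3-[2-hydroxy-3-methyl-1-(triethylsilyloxy)but-3-en-1-yl]-3-methyl-4-(tert-butyldimethylsilyloxy)cyclopentan-1-one | O[C@H](C(C)=C)[C@H](O[Si](CC)(CC)CC)[C@@]1(C)[C@@H](C(OC)OC)C(=O)C[C@@H]1O[Si](C)(C)C(C)(C)C | intermediate
14 | cis-fused 1-methoxy-4a-methyl-3-(prop-1-en-2-yl)-4-(triethylsilyloxy)-5-(tert-butyldimethylsilyloxy)hexahydrocyclopenta[c]pyran-7(1H)-one (anomeric mixture) | COC1O[C@H](C(C)=C)[C@H](O[Si](CC)(CC)CC)[C@@]2(C)[C@@H]1C(=O)C[C@@H]2O[Si](C)(C)C(C)(C)C | intermediate (not isolated)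
15 | cis-fused 4a-methyl-1-(phenylsulfanyl)-3-(prop-1-en-2-yl)-4-(triethylsilyloxy)-5-(tert-butyldimethylsilyloxy)hexahydrocyclopenta[c]pyran-7(1H)-one (anomeric mixture) | c1ccccc1SC1O[C@H](C(C)=C)[C@H](O[Si](CC)(CC)CC)[C@@]2(C)[C@@H]1C(=O)C[C@@H]2O[Si](C)(C)C(C)(C)C | intermediate
16 | cis-fused 4a-methyl-1-(phenylsulfanyl)-7-(propan-2-yl)-3-(prop-1-en-2-yl)-4-(triethylsilyloxy)-5-(tert-butyldimethylsilyloxy)octahydrocyclopenta[c]pyran-7-ol (anomeric mixture) | c1ccccc1SC1O[C@H](C(C)=C)[C@H](O[Si](CC)(CC)CC)[C@@]2(C)[C@@H]1[C@](O)(C(C)C)C[C@@H]2O[Si](C)(C)C(C)(C)C | intermediate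
17 | 6-lithio-oxane from 16 (C6–Li trans to the 2-propenyl group; C4 lithium alkoxide) | [Li][C@H]1O[C@H](C(C)=C)[C@H](O[Si](CC)(CC)CC)[C@@]2(C)[C@@H]1[C@](O[Li])(C(C)C)C[C@@H]2O[Si](C)(C)C(C)(C)C | intermediate (not isolated)
18 | 2β-(tert-butyldimethylsilyloxy)-10α-(triethylsilyloxy)dauc-8-ene-4α,6β-diol | O[C@H]1CC(C)=C[C@H](O[Si](CC)(CC)CC)[C@@]2(C)[C@@H]1[C@](O)(C(C)C)C[C@@H]2O[Si](C)(C)C(C)(C)C | intermediate
19 | 2β-(tert-butyldimethylsilyloxy)dauc-8-ene-4α,6β,10α-triol | O[C@H]1CC(C)=C[C@H](O)[C@@]2(C)[C@@H]1[C@](O)(C(C)C)C[C@@H]2O[Si](C)(C)C(C)(C)C | intermediate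
20 | 8α,9α-epoxy-2β-(tert-butyldimethylsilyloxy)daucane-4α,6β,10α-triol | O[C@H]1C[C@]2(C)O[C@@H]2[C@H](O)[C@@]2(C)[C@@H]1[C@](O)(C(C)C)C[C@@H]2O[Si](C)(C)C(C)(C)C | intermediate
21 | 6β,10α-bis(angeloyloxy)-8α,9α-epoxy-2β-(tert-butyldimethylsilyloxy)daucan-4α-ol | C/C=C(/C)C(=O)O[C@H]1C[C@]2(C)O[C@@H]2[C@H](OC(=O)/C(C)=C\C)[C@@]2(C)[C@@H]1[C@](O)(C(C)C)C[C@@H]2O[Si](C)(C)C(C)(C)C | intermediate
22 | 6β,10α-bis(angeloyloxy)-8α,9α-epoxydaucane-2β,4α-diol (CNP0265715.3) | C/C=C(/C)C(=O)O[C@H]1C[C@]2(C)O[C@@H]2[C@H](OC(=O)/C(C)=C\C)[C@@]2(C)[C@@H]1[C@](O)(C(C)C)C[C@@H]2O | target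

**Step count and risks**

Total steps: 16. Longest linear sequence: 15 (steps 1–5 and 7–16; step 6 is a one-step branch).

Steps most likely to fail:

Step 12 (the step with the new-method label). The lithiated oxane may be protonated by the solvent, or contract by the [1,2] shift, before it reaches the conformer with the 2-propenyl group axial over the ring oxygen, so that little C6–C7 bonding occurs. The fallback closes the same bond by cationic chemistry. It sets out from 13: SnBr4 in CH2Cl2 at −78 °C would ionise the acetal to the cyclic C6 oxocarbenium ion, which the 2-propenyl terminus attacks (Prins cyclisation) with bromide capture at C8, giving the oxygen-bridged bromide 8-bromo-6β,9β-epoxy-10α-(triethylsilyloxy)-2β-(tert-butyldimethylsilyloxy)daucan-4-one F1. Zinc dust in ethanol/NH4Cl at 60 °C would open the bridge by reductive β-elimination (Boord olefin synthesis) to 6β-hydroxy-10α-(triethylsilyloxy)-2β-(tert-butyldimethylsilyloxy)dauc-8-en-4-one F2. Addition of i-PrMgCl/CeCl3 as in step 11 would then give 18, where the route is rejoined.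

Step 3. Transfer of the vinyl group to the β,β-disubstituted, γ-silyloxy enone may be slow, so that 1,2-addition or loss of the silyloxy group takes over.

Step 11. The secondary Grignard reagent may enolise the ketone (which would expel the ring oxygen or the silyloxy group by β-elimination), reduce it by β-hydride transfer, or add with poor facial selectivity. The fallback uses an sp2 nucleophile and a late hydrogenation. It sets out from 15: 2-propenylmagnesium bromide/CeCl3 would give the 2-propenyl carbinol corresponding to 16, F3. The rearrangement of step 12 would then give 4-(prop-1-en-2-yl)-2β-(tert-butyldimethylsilyloxy)-10α-(triethylsilyloxy)dauc-8-ene-4α,6β-diol F4. Hydrogenation of its 1,1-disubstituted alkene with H2 and RhCl(PPh3)3 in benzene, which should leave the trisubstituted ring alkene untouched, returns to 18.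

Further compounds
F1 | step 12 | 8-bromo-6β,9β-epoxy-10α-(triethylsilyloxy)-2β-(tert-butyldimethylsilyloxy)daucan-4-one (C8 epimers) | O1[C@H]2CC(C)(Br)[C@@H]1[C@H](O[Si](CC)(CC)CC)[C@@]1(C)[C@@H]2C(=O)C[C@@H]1O[Si](C)(C)C(C)(C)C
F2 | step 12 | 6β-hydroxy-10α-(triethylsilyloxy)-2β-(tert-butyldimethylsilyloxy)dauc-8-en-4-one | O[C@H]1CC(C)=C[C@H](O[Si](CC)(CC)CC)[C@@]2(C)[C@@H]1C(=O)C[C@@H]2O[Si](C)(C)C(C)(C)C
F3 | step 11 | cis-fused 4a-methyl-1-(phenylsulfanyl)-3,7-di(prop-1-en-2-yl)-4-(triethylsilyloxy)-5-(tert-butyldimethylsilyloxy)octahydrocyclopenta[c]pyran-7-ol | c1ccccc1SC1O[C@H](C(C)=C)[C@H](O[Si](CC)(CC)CC)[C@@]2(C)[C@@H]1[C@](O)(C(C)=C)C[C@@H]2O[Si](C)(C)C(C)(C)C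
F4 | step 11 | 4-(prop-1-en-2-yl)-2β-(tert-butyldimethylsilyloxy)-10α-(triethylsilyloxy)dauc-8-ene-4α,6β-diol (2-propenyl in place of isopropyl in 18) | O[C@H]1CC(C)=C[C@H](O[Si](CC)(CC)CC)[C@@]2(C)[C@@H]1[C@](O)(C(C)=C)C[C@@H]2O[Si](C)(C)C(C)(C)C
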